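## Retrosynthetic overview

1. Target 26 ⇐ allylic alcohol 24: C2 carbinol oxidation and C2–OH-directed epoxidation (sets C1, C10); the C6/C9 acetates follow reduction of a C9 ketone (sets C9).
2. Key disconnection C4–C9: Grob ring expansion of the cis-fused bicyclo[4.4.0]decane amino alcohol 18 gives the ten-membered ring 20 (C9 ketone + 4(15)-methylene). The same base treatment unveils the lactone methylene from a second CH2NMe3+ group.
3. Ring B and the γ-lactone: annulation of ring A diketone 8 with a butenolide γ-anion equivalent (C8–C9 by 1,2-addition, C6–C7 by ring-closing Michael addition); C5 by hydroxyl-directed reduction.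
4. Ring A (4) from silyloxyacetaldehyde 1 and ethyl vinyl ketone 2 by organocatalytic Michael/aldol annulation; quaternary C4 by aldol, oxidation and Mannich reaction.
5. Order of ring formation: ring A → ring B and lactone (one flask) → ten-membered ring (ring expansion) → epoxide.

Assumption: germacrane numbering is used for every intermediate (C1–C10 = ring carbons of the target, C11–C13 = lactone carbons, C14 = methyl on C10, C15 = methylene on C4); in the bicyclic compounds ring A = C1, C2, C3, C4, C9, C10 and ring B = C4–C9; compounds 1, 2, 5, 9 and 17 are purchased.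

## Route

Step 1
Reactants: 1 2-[(tert-butyldimethylsilyl)oxy]acetaldehyde; 2 pent-1-en-3-one (ethyl vinyl ketone)
Product: 4 (4S)-4-[(tert-butyldimethylsilyl)oxy]-2-methylcyclohex-2-en-1-one, via keto aldehyde 3 (not isolated)
Conditions: (R)-α,α-diphenylprolinol trimethylsilyl ether (10 mol%), ethyl 3,4-dihydroxybenzoate (20 mol%), neat, 4 °C; then Bn2NH·CF3CO2H (20 mol%), toluene, 50 °C
Reagents that add atoms: none
Why: Enamine-catalysed Michael addition of the aldehyde to the vinyl ketone followed by intramolecular aldol condensation (organocatalytic Robinson annulation); the diarylprolinol ether shields one face of the (E)-enamine and sets C2 as (S), the only stereocentre introduced by a chiral catalyst.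

Step 2
Reactants: 4 (4S)-4-[(tert-butyldimethylsilyl)oxy]-2-methylcyclohex-2-en-1-one; 5 2-[(4-methoxybenzyl)oxy]acetaldehyde
Product: 6 aldol adduct (C4 side chain CH(OH)CH2OPMB trans to the C2 silyloxy group)
Conditions: LiN(i-Pr)2, THF, −78 °C; then 5, −78 °C; NH4Cl quench
Reagents that add atoms: none
Why: Aldol addition of the kinetic α'-lithium enolate (C4), which is attacked trans to the C2 silyloxy group; the two new centres are removed or reset in steps 3 and 4, so the diastereomer ratio is of no consequence.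

Step 3
Reactants: 6 aldol adduct
Product: 7 β-diketone (C4 acyl group C(=O)CH2OPMB; enolised)
Conditions: Dess–Martin periodinane, NaHCO3, CH2Cl2, 0 °C to rt
Reagents that add atoms: none
Why: Dess–Martin oxidation of the β-hydroxy ketone to the enolised β-diketone; silyl ether, PMB ether and enone are inert.

Step 4
Reactants: 7 β-diketone
Product: 8 Mannich base (quaternary C4 carrying CH2NMe2 trans to the C2 silyloxy group)
Conditions: Me2N=CH2+ I− (Eschenmoser's salt), Et3N, CH2Cl2, 0 °C to rt; used without storage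
Reagents that add atoms: N,N-dimethylmethyleneiminium iodide, C=[N+](C)C.[I-]
Why: Mannich reaction of the enol carbon C4 with the iminium ion, which enters axially on the face opposite the C2 silyloxy group and so fixes the quaternary centre that later relays chirality to C9 and C8.

Step 5
Reactants: 9 furan-2(5H)-one
Product: 10 2-[(triisopropylsilyl)oxy]furan
Conditions: i-Pr3SiOTf, Et3N, CH2Cl2, 0 °C
Reagents that add atoms: triisopropylsilyl trifluoromethanesulfonate, CC(C)[Si](OS(=O)(=O)C(F)(F)F)(C(C)C)C(C)C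
Why: O-silylation of the butenolide dienolate (silyl dienol ether formation) gives the aromatic silyloxyfuran.

Step 6
Reactants: 8 Mannich base; 10 2-[(triisopropylsilyl)oxy]furan
Product: 14 tricyclic keto lactone (ring A + ring B + cis γ-lactone; C5 ketone; C9 tertiary alcohol), via lithiofuran 11 (not isolated), via furyl carbinol 12 (not isolated), via butenolide 13 (not isolated)
Conditions: 10, n-BuLi, THF, −78 to −20 °C; 8, LiN(SiMe3)2 (1.05 equiv), THF, −78 °C; combine, −78 °C; AcOH then Bu4NF, −20 °C; DBU, rt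
Reagents that add atoms: n-butyllithium, [Li]CCCC (its lithium is found in intermediate 11 only)
Why: Proposed new method: a 5-lithio-2-silyloxyfuran serves as a hard butenolide γ-anion that adds 1,2 to the C9 enone carbonyl (the C5 ketone is masked as its lithium enolate; attack anti to the axial CH2NMe2 group), buffered fluoride then unmasks the butenolide without acid, and DBU closes ring B by Michael addition of the C6 enolate to C7 under equilibrating conditions (C8 epimerisable through the furanolate, retro-Michael possible), funnelling to the cis-fused lactone with O8 anti to the axial C9 hydroxyl and C6-OPMB and C7–C11 equatorial, which sets C6, C7 and C8; the closest known reaction types are carbonyl additions of 5-lithio-2-methoxyfuran and base-mediated intramolecular Michael additions to butenolides.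

Step 7
Reactants: 14 tricyclic keto lactone
Product: 15 C5 alcohol (5R; 1,3-anti to the C9 hydroxyl; trans to the C6 ether)
Conditions: Me4NBH(OAc)3, MeCN/AcOH, −25 °C
Reagents that add atoms: none
Why: Evans–Saksena hydroxyl-directed reduction: the axial C9 hydroxyl binds the triacetoxyborohydride and delivers hydride intramolecularly to the syn-axial face of the C5 ketone, giving the equatorial (5R) alcohol.

Step 8
Reactants: 15 C5 alcohol
Product: 16 bis(dimethylaminomethyl) diol (second CH2NMe2 on lactone carbon C11)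
Conditions: LiN(i-Pr)2 (3.3 equiv), THF, −78 °C; Me2N=CH2+ I−, −78 to 0 °C; NH4Cl quench
Reagents that add atoms: N,N-dimethylmethyleneiminium iodide, C=[N+](C)C.[I-]
Why: Mannich reaction of the lactone lithium enolate with Eschenmoser's salt (first half of the classical α-methylenation), done before the epimerisable ester is present; the iminium enters from the convex lactone face and the C11 centre is erased in step 10.

Step 9
Reactants: 16 bis(dimethylaminomethyl) diol; 17 (R)-2-methylbutanoic acid
Product: 18 C5 (R)-2-methylbutanoate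
Conditions: DCC, DMAP, CH2Cl2, rt
Reagents that add atoms: none
Why: Steglich esterification; only the secondary C5 hydroxyl reacts (the C9 hydroxyl is tertiary) and the α-stereocentre of the acid is not enolised under carbodiimide activation.

Step 10
Reactants: 18 C5 (R)-2-methylbutanoate
Product: 20 ten-membered (Z)-enone (C9 ketone; 4(15)- and 11(13)-methylene groups), via bis-ammonium diiodide 19 (not isolated)
Conditions: MeI, MeCN, rt; evaporate; KOt-Bu (2.2 equiv), THF, −40 to 0 °C
Reagents that add atoms: iodomethane, CI (its methyl groups are found in intermediate 19 only)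
Why: Grob fragmentation as ring expansion: the C9 alkoxide expels NMe3 from C15 while the ring-fusion C4–C9 bond breaks (antiperiplanar alignment by rotation about C4–C15, no β-hydrogen for Hofmann elimination), giving the C9 ketone, the 4(15)-methylene and a (Z)-C1=C10 bond inherited from ring A, and the lactone ammonium eliminates by E1cB to the 11(13)-methylene; the C5 ester is trans-1,3 to O9 and cannot migrate.

Step 11
Reactants: 20 ten-membered (Z)-enone
Product: 21 C6 alcohol
Conditions: DDQ, CH2Cl2/pH 7 buffer, 0 °C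
Reagents that add atoms: none
Why: Oxidative cleavage of the PMB ether by DDQ, done before the ketone is reduced so that no allylic alcohol is exposed to the oxidant.

Step 12
Reactants: 21 C6 alcohol
Product: 22 6,9-diol (9R)
Conditions: NaBH4, CeCl3·7H2O, MeOH, −78 °C
Reagents that add atoms: none
Why: Luche 1,2-reduction of the enone, faster than attack on esters or the lactone methylene; Felkin–Anh addition anti to the C8–O(lactone) bond gives the 8,9-threo (9R) allylic alcohol.

Step 13
Reactants: 22 6,9-diol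
Product: 23 6,9-diacetate
Conditions: Ac2O, DMAP, pyridine, CH2Cl2, 0 °C to rt
Reagents that add atoms: acetic anhydride, CC(=O)OC(C)=O
Why: DMAP-catalysed acetylation of both free secondary hydroxyls in one operation, fast enough to outrun acyl migration from O5.

Step 14
Reactants: 23 6,9-diacetate
Product: 24 C2 allylic alcohol
Conditions: HF·pyridine, pyridine, THF, 0 °C to rt
Reagents that add atoms: none
Why: Fluoride desilylation of the C2 silyl ether; esters, lactone and alkenes are inert to buffered HF·pyridine.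

Step 15
Reactants: 24 C2 allylic alcohol
Product: 25 1,10-epoxy alcohol (1S,10S)
Conditions: VO(acac)2 (5 mol%), t-BuOOH, CH2Cl2, 0 °C
Reagents that add atoms: tert-butyl hydroperoxide, CC(C)(C)OO
Why: Vanadium-catalysed hydroxyl-directed epoxidation: the alkoxide-bound vanadium peroxide delivers oxygen to the (Z)-C1=C10 face syn to the C2 hydroxyl (cis-epoxy alcohol, as for eight- and nine-membered (Z)-cycloalkenols), setting C1 and C10; the homoallylic 4(15)-ene reacts far more slowly and the lactone methylene not at all.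

Step 16
Reactants: 25 1,10-epoxy alcohol
Product: 26 CNP0256300.1 (target)
Conditions: Dess–Martin periodinane, NaHCO3, CH2Cl2, 0 °C
Reagents that add atoms: none
Why: Dess–Martin oxidation of the epoxy alcohol to the α,β-epoxy ketone under buffered, non-enolising conditions, so the β,γ-placed 4(15)-ene does not move into conjugation; the C2 centre that carried the chirality is erased here.

## Compound list

1 | 2-[(tert-butyldimethylsilyl)oxy]acetaldehyde | O=CCO[Si](C)(C)C(C)(C)C | starting material
2 | pent-1-en-3-one (ethyl vinyl ketone) | C=CC(=O)CC | starting material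
3 | (2S)-2-[(tert-butyldimethylsilyl)oxy]-5-oxoheptanal | CCC(=O)CC[C@H](O[Si](C)(C)C(C)(C)C)C=O | intermediate (not isolated)
4 | (4S)-4-[(tert-butyldimethylsilyl)oxy]-2-methylcyclohex-2-en-1-one (ring A; carbonyl = C9, CH–OTBS = C2) | O=C1CC[C@H](O[Si](C)(C)C(C)(C)C)C=C1C | intermediate
5 | 2-[(4-methoxybenzyl)oxy]acetaldehyde | O=CCOCc1ccc(OC)cc1 | starting material
6 | (4S)-4-[(tert-butyldimethylsilyl)oxy]-6-{1-hydroxy-2-[(4-methoxybenzyl)oxy]ethyl}-2-methylcyclohex-2-en-1-one, side chain trans to OTBS (major anti-aldol isomer drawn) | [C@H]1([C@H](O)COCc2ccc(OC)cc2)C[C@H](O[Si](C)(C)C(C)(C)C)C=C(C)C1=O | intermediate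
7 | (4S)-4-[(tert-butyldimethylsilyl)oxy]-6-{[(4-methoxybenzyl)oxy]acetyl}-2-methylcyclohex-2-en-1-one, drawn as its ring enol | O=C(COCc1ccc(OC)cc1)C1=C(O)C(C)=C[C@@H](O[Si](C)(C)C(C)(C)C)C1 | intermediate
8 | 6-[(dimethylamino)methyl]-6-{[(4-methoxybenzyl)oxy]acetyl}-4-[(tert-butyldimethylsilyl)oxy]-2-methylcyclohex-2-en-1-one, quaternary C4 with CH2NMe2 trans to OTBS | CN(C)C[C@@]1(C(=O)COCc2ccc(OC)cc2)C[C@H](O[Si](C)(C)C(C)(C)C)C=C(C)C1=O | intermediate
9 | furan-2(5H)-one | O=C1OCC=C1 | starting material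
10 | 2-[(triisopropylsilyl)oxy]furan | CC(C)[Si](Oc1ccco1)(C(C)C)C(C)C | intermediate
11 | 5-lithio-2-[(triisopropylsilyl)oxy]furan | [Li]c1ccc(O[Si](C(C)C)(C(C)C)C(C)C)o1 | intermediate (not isolated)
12 | furyl carbinol: 8 with C9 converted into a tertiary alcohol carrying the 5-[(triisopropylsilyl)oxy]furan-2-yl group trans to CH2NMe2 | CN(C)C[C@@]1(C(=O)COCc2ccc(OC)cc2)C[C@H](O[Si](C)(C)C(C)(C)C)C=C(C)[C@]1(O)c3ccc(O[Si](C(C)C)(C(C)C)C(C)C)o3 | intermediate (not isolated)
13 | butenolide: C9 tertiary alcohol carrying the (2R)-5-oxo-2,5-dihydrofuran-2-yl group (C8) | CN(C)C[C@@]1(C(=O)COCc2ccc(OC)cc2)C[C@H](O[Si](C)(C)C(C)(C)C)C=C(C)[C@]1(O)[C@@H]3OC(=O)C=C3 | intermediate (not isolated)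
14 | tricyclic keto lactone: cis-fused rings A/B (C9–OH cis to C4–CH2NMe2), C5 ketone, C6 OPMB trans to C7–C11, cis γ-lactone at C7/C8 with O8 trans to C9–OH, C2 OTBS, C1=C10 alkene | C1C(=O)O[C@@H]2[C@H]1[C@@H](OCc4ccc(OC)cc4)C(=O)[C@]3(CN(C)C)C[C@H](O[Si](C)(C)C(C)(C)C)C=C(C)[C@]23O | intermediate
15 | C5 alcohol of 14 (5R; hydroxyl anti to C9–OH, trans to C6 OPMB) | C1C(=O)O[C@@H]2[C@H]1[C@@H](OCc4ccc(OC)cc4)[C@H](O)[C@]3(CN(C)C)C[C@H](O[Si](C)(C)C(C)(C)C)C=C(C)[C@]23O | intermediate
16 | 15 carrying a second CH2NMe2 group on lactone carbon C11 (exo face) | CN(C)C[C@@H]1C(=O)O[C@@H]2[C@H]1[C@@H](OCc4ccc(OC)cc4)[C@H](O)[C@]3(CN(C)C)C[C@H](O[Si](C)(C)C(C)(C)C)C=C(C)[C@]23O | intermediate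
17 | (R)-2-methylbutanoic acid | CC[C@@H](C)C(=O)O | starting material
18 | C5 (R)-2-methylbutanoate of 16 | CN(C)C[C@@H]1C(=O)O[C@@H]2[C@H]1[C@@H](OCc4ccc(OC)cc4)[C@H](OC(=O)[C@H](C)CC)[C@]3(CN(C)C)C[C@H](O[Si](C)(C)C(C)(C)C)C=C(C)[C@]23O | intermediate
19 | bis(trimethylammonium) diiodide of 18 | C[N+](C)(C)C[C@@H]1C(=O)O[C@@H]2[C@H]1[C@@H](OCc4ccc(OC)cc4)[C@H](OC(=O)[C@H](C)CC)[C@]3(C[N+](C)(C)C)C[C@H](O[Si](C)(C)C(C)(C)C)C=C(C)[C@]23O.[I-].[I-] | intermediate (not isolated)
20 | (1(10)Z)-2-[(tert-butyldimethylsilyl)oxy]-6-[(4-methoxybenzyl)oxy]-5-{[(2R)-2-methylbutanoyl]oxy}-9-oxogermacra-1(10),4(15),11(13)-trien-12,8-olide | C=C1C(=O)O[C@@H]2[C@H]1[C@@H](OCc3ccc(OC)cc3)[C@H](OC(=O)[C@H](C)CC)C(=C)C[C@H](O[Si](C)(C)C(C)(C)C)/C=C(/C)C2=O | intermediate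
21 | 6-hydroxy analogue of 20 (PMB removed) | C=C1C(=O)O[C@@H]2[C@H]1[C@@H](O)[C@H](OC(=O)[C@H](C)CC)C(=C)C[C@H](O[Si](C)(C)C(C)(C)C)/C=C(/C)C2=O | intermediate
22 | (9R)-6,9-diol (C9 ketone of 21 reduced) | C=C1C(=O)O[C@@H]2[C@H]1[C@@H](O)[C@H](OC(=O)[C@H](C)CC)C(=C)C[C@H](O[Si](C)(C)C(C)(C)C)/C=C(/C)[C@H]2O | intermediate
23 | 6,9-diacetate of 22 | C=C1C(=O)O[C@@H]2[C@H]1[C@@H](OC(C)=O)[C@H](OC(=O)[C@H](C)CC)C(=C)C[C@H](O[Si](C)(C)C(C)(C)C)/C=C(/C)[C@H]2OC(C)=O | intermediate
24 | (2S)-2-hydroxy-6,9-diacetate (silyl group removed) | C=C1C(=O)O[C@@H]2[C@H]1[C@@H](OC(C)=O)[C@H](OC(=O)[C@H](C)CC)C(=C)C[C@H](O)/C=C(/C)[C@H]2OC(C)=O | intermediate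
25 | (1S,10S)-1,10-epoxy-2-hydroxy compound (epoxide syn to C2–OH) | C=C1C(=O)O[C@@H]2[C@H]1[C@@H](OC(C)=O)[C@H](OC(=O)[C@H](C)CC)C(=C)C[C@H](O)[C@@H]1O[C@]1(C)[C@H]2OC(C)=O | intermediate
26 | CNP0256300.1: (1R,5R,6R,7R,8R,9S,10R)-6,9-diacetoxy-1,10-epoxy-5-{[(2R)-2-methylbutanoyl]oxy}-2-oxogermacra-4(15),11(13)-dien-12,8-olide | C=C1C(=O)O[C@@H]2[C@H]1[C@@H](OC(C)=O)[C@H](OC(=O)[C@H](C)CC)C(=C)CC(=O)[C@@H]1O[C@]1(C)[C@H]2OC(C)=O | target

## Step count and risks

Total steps: 16. Longest linear sequence: 15 (steps 1–4 and 6–16); step 5 is a one-step side branch.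

The three steps most likely to fail:

Step 6 (the proposed new annulation). Risks are incomplete 1,2-addition to the hindered enone, loss of the furanolate by retro-aldol, and a wrong C8/C9 relationship. Fallback with known chemistry, setting out from 8 and coming back at 13 (then 14): the established butenolide γ-anion equivalent 5-lithio-2-methoxyfuran (from 2-methoxyfuran and n-BuLi) is added to the lithium enolate of 8 to give the methoxyfuryl carbinol F1. Mild hydrolysis (oxalic acid on wet silica gel, CH2Cl2, 0 °C) converts its methoxyfuran into butenolide 13, which is now isolated. A separate DBU-mediated Michael cyclisation gives 14.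

Step 12 (facial selectivity of the C9 reduction in the ten-membered ring). Fallback setting out from 20 and coming back at 23: if hydride adds from the other face, 20 is reduced directly (NaBH4, CeCl3·7H2O) to the 9-epimeric allylic alcohol F2. Mitsunobu reaction with acetic acid (PPh3, DIAD) inverts C9 and installs the acetate, giving the (9R)-acetate F3. DDQ then removes the PMB group to give the C6 alcohol F4, and acetylation (Ac2O, DMAP) gives 23.

Step 15 (face of the directed epoxidation). Fallback setting out from 24 and coming back at 26: if oxygen is delivered to the wrong face, 24 is oxidised with Dess–Martin periodinane to the cross-conjugated enone F5. Reagent-controlled reduction (Me-CBS oxazaborolidine, catecholborane, −78 °C) gives the C2-epimeric allylic alcohol F6, whose hydroxyl sits on the other face. VO(acac)2/t-BuOOH then gives the epoxy alcohol F7 with the required (1S,10S) epoxide, and Dess–Martin oxidation gives 26. This works because the C2 centre is erased in the last step.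

Further compounds
F1 | step 6 | methoxyfuryl carbinol: 8 with C9 converted into a tertiary alcohol carrying a 5-methoxyfuran-2-yl group | CN(C)C[C@@]1(C(=O)COCc2ccc(OC)cc2)C[C@H](O[Si](C)(C)C(C)(C)C)C=C(C)[C@]1(O)c3ccc(OC)o3
F2 | step 12 | 9-epimeric (9S) allylic alcohol from 20 (C6 OPMB, C2 OTBS retained) | C=C1C(=O)O[C@@H]2[C@H]1[C@@H](OCc3ccc(OC)cc3)[C@H](OC(=O)[C@H](C)CC)C(=C)C[C@H](O[Si](C)(C)C(C)(C)C)/C=C(/C)[C@@H]2O
F3 | step 12 | (9R)-acetate with C6 OPMB and C2 OTBS | C=C1C(=O)O[C@@H]2[C@H]1[C@@H](OCc3ccc(OC)cc3)[C@H](OC(=O)[C@H](C)CC)C(=C)C[C@H](O[Si](C)(C)C(C)(C)C)/C=C(/C)[C@H]2OC(C)=O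
F4 | step 12 | (9R)-acetate with free C6 hydroxyl and C2 OTBS | C=C1C(=O)O[C@@H]2[C@H]1[C@@H](O)[C@H](OC(=O)[C@H](C)CC)C(=C)C[C@H](O[Si](C)(C)C(C)(C)C)/C=C(/C)[C@H]2OC(C)=O
F5 | step 15 | 2-oxo-1(10)Z-enone 6,9-diacetate | C=C1C(=O)O[C@@H]2[C@H]1[C@@H](OC(C)=O)[C@H](OC(=O)[C@H](C)CC)C(=C)CC(=O)/C=C(/C)[C@H]2OC(C)=O
F6 | step 15 | (2R)-2-hydroxy epimer of 24 | C=C1C(=O)O[C@@H]2[C@H]1[C@@H](OC(C)=O)[C@H](OC(=O)[C@H](C)CC)C(=C)C[C@@H](O)/C=C(/C)[C@H]2OC(C)=O
F7 | step 15 | C2 epimer of 25 with the (1S,10S) epoxide | C=C1C(=O)O[C@@H]2[C@H]1[C@@H](OC(C)=O)[C@H](OC(=O)[C@H](C)CC)C(=C)C[C@@H](O)[C@@H]1O[C@]1(C)[C@H]2OC(C)=O
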